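**Retrosynthetic overview**

- The target is a (2S)-naringenin unit joined through its C6 to C4 of a trans-(3R,4S)-isoflavan. The pyranone ring is opened last-made-first at C4–C4a (Friedel–Crafts acylation) and at O1–C2 (Mitsunobu etherification of the para-oxygen of the phloroglucinol ring with an (R)-β-hydroxy ester).
- The chroman ring C is opened at O1–C2 (intramolecular Mitsunobu) to a 2,3,3-triarylpropan-1-ol, whose CH2OH comes from a one-carbon boron homologation and oxidation.
- The strategy rests on the adjacent stereocentres C4 (a diarylmethine bearing ring A and the phloroglucinol ring) and C3 (bearing the 3-hydroxy-2,4-dimethoxyphenyl ring and the C2 methylene). The chain C4–C3–C2 is grown one carbon at a time on boron: dichloromethyllithium inserts C3 next to C4, and the B-ring Grignard reagent then makes C3–C1'.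
- The chiral-diol diarylmethyl boronic ester comes from CuCl-catalysed enantioselective 1,6-borylation of a para-quinone methide, itself made from an aryllithium and a protected salicylaldehyde.
- Ring order: no ring in the key step; chroman ring C first, flavanone pyranone ring last; all benzene rings are bought.

Key step: step 11

Remark: the sense of induction of the ruthenium transfer-hydrogenation catalyst (step 19) is taken from the usual models for this catalyst family; for it and for the CuCl/bisphosphine catalyst (step 5), whichever ligand antipode delivers the stated configuration is the one to be used.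

**Route**

Step 1
Reactants: 1 4-(benzyloxy)-2-hydroxybenzaldehyde
Product: 2 4-(benzyloxy)-2-(methoxymethoxy)benzaldehyde
Conditions: MOMCl, i-Pr2NEt, CH2Cl2, 0 °C → rt
Reagents that add atoms: chloromethyl methyl ether COCCl
Why: O-alkylation of the phenol (MOM acetal protection) should proceed cleanly and gives an ortho-oxygen group that can later be removed without touching benzyl or silyl ethers.

Step 2
Reactants: 3 3,5-bis(benzyloxy)phenol
Product: 4 [3,5-bis(benzyloxy)phenoxy]triisopropylsilane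
Conditions: TIPSCl, imidazole, DMF, rt
Reagents that add atoms: triisopropylsilyl chloride CC(C)[Si](Cl)(C(C)C)C(C)C
Why: Silylation of the only free phenol gives a bulky silyl ether that marks the future para-oxygen and shields its two neighbouring ring positions from metalation.

Step 3
Reactants: 4 [3,5-bis(benzyloxy)phenoxy]triisopropylsilane; 2 4-(benzyloxy)-2-(methoxymethoxy)benzaldehyde
Product: 7 racemic [4-(benzyloxy)-2-(methoxymethoxy)phenyl][2,6-bis(benzyloxy)-4-(triisopropylsilyloxy)phenyl]methyl acetate, via aryllithium 5 (not isolated), via lithium alkoxide 6 (not isolated)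
Conditions: n-BuLi, TMEDA, THF, −20 → 0 °C; 2, −78 °C; Ac2O, −78 → 0 °C
Reagents that add atoms: acetic anhydride CC(=O)OC(C)=O
Why: Directed ortho-metalation should remove the proton flanked by the two benzyloxy groups, the aryllithium adds 1,2 to the aldehyde and the alkoxide is trapped as the acetate; the carbinol centre is racemic and is erased in step 4.

Step 4
Reactants: 7 racemic diarylmethyl acetate
Product: 8 3,5-bis(benzyloxy)-4-{[4-(benzyloxy)-2-(methoxymethoxy)phenyl]methylidene}cyclohexa-2,5-dien-1-one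
Conditions: TBAF, THF, −20 → 0 °C; rapid filtration, used at once
Reagents that add atoms: none
Why: Fluoride desilylation gives the phenoxide, which expels acetate by 1,6-elimination to the para-quinone methide; the two vinylogous-ester benzyloxy groups and the electron-rich aryl group stabilise it and the symmetric ring leaves no E/Z question.

Step 5
Reactants: 8 para-quinone methide
Product: 10 potassium (S)-[4-(benzyloxy)-2-(methoxymethoxy)phenyl][2,6-bis(benzyloxy)-4-hydroxyphenyl]methyl trifluoroborate, via pinacol boronate 9 (not isolated)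
Conditions: B2pin2, CuCl (5 mol %), Ph-BPE (6 mol %, the enantiomer that delivers the (S)-boronate), NaOt-Bu (10 mol %), MeOH, THF, 0 °C; then KHF2 (aq), MeOH, rt
Reagents that add atoms: bis(pinacolato)diboron CC1(C)OB(B2OC(C)(C)C(C)(C)O2)OC1(C)C; potassium hydrogen difluoride F.[F-].[K+]
Why: Enantioselective 1,6-conjugate borylation of a para-quinone methide, in which the chiral bisphosphine–CuCl-derived boryl species adds to one face of the exocyclic carbon and rearomatisation drives the addition, should set C4 as S, and KHF2 converts the protodeboronation-prone phenol boronate directly into a salt that is isolated without silica.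

Step 6
Reactants: 10 potassium (S)-trifluoroborate; 11 (1R,2R)-1,2-dicyclohexylethane-1,2-diol
Product: 12 3,5-bis(benzyloxy)-4-{(S)-[4-(benzyloxy)-2-(methoxymethoxy)phenyl][(4R,5R)-4,5-dicyclohexyl-1,3,2-dioxaborolan-2-yl]methyl}phenol
Conditions: TMSCl, Et3N, MeCN, 0 °C → rt
Reagents that add atoms: none
Why: Fluorophile-driven ester exchange, in which TMSCl strips fluoride from boron and the diol captures it as the robust dioxaborolane, breaks no bond to C4, and the two C4 epimers are now diastereomers so that any minor one can be removed here.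

Step 7
Reactants: 12 phenol boronic ester
Product: 13 (4R,5R)-2-{(S)-[4-(benzyloxy)-2-(methoxymethoxy)phenyl][2,6-bis(benzyloxy)-4-(triisopropylsilyloxy)phenyl]methyl}-4,5-dicyclohexyl-1,3,2-dioxaborolane
Conditions: TIPSCl, imidazole, DMF, rt
Reagents that add atoms: triisopropylsilyl chloride CC(C)[Si](Cl)(C(C)C)C(C)C
Why: Silylation of the unhindered para-phenol under Lewis-acid-free conditions (the MOM acetal and the boronic ester are spared) removes the only acidic proton before the organolithium steps.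

Step 8
Reactants: 14 2,6-dimethoxyphenol
Product: 15 2-(benzyloxy)-1,3-dimethoxybenzene
Conditions: BnBr, K2CO3, DMF, rt
Reagents that add atoms: benzyl bromide BrCc1ccccc1
Why: Williamson benzylation of the phenol is routine and gives a group that is removed in the final hydrogenolysis.

Step 9
Reactants: 15 2-(benzyloxy)-1,3-dimethoxybenzene
Product: 16 2-(benzyloxy)-4-bromo-1,3-dimethoxybenzene
Conditions: NBS, MeCN, 0 °C → rt
Reagents that add atoms: N-bromosuccinimide O=C1CCC(=O)N1Br
Why: Electrophilic aromatic bromination should go to the position para to one methoxy and ortho to the other, since the position para to the benzyloxy group is meta to both methoxy groups.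

Step 10
Reactants: 16 2-(benzyloxy)-4-bromo-1,3-dimethoxybenzene
Product: 17 [3-(benzyloxy)-2,4-dimethoxyphenyl]magnesium bromide (THF solution, titrated)
Conditions: Mg turnings, I2 (cat.), THF, reflux
Reagents that add atoms: magnesium [Mg]
Why: Grignard formation by insertion of magnesium into the aryl bromide is standard and the ether groups are inert to it.

Step 11
Reactants: 13 diarylmethyl boronic ester of diol 11; 17 [3-(benzyloxy)-2,4-dimethoxyphenyl]magnesium bromide
Product: 19 (1R,2S)-1-[3-(benzyloxy)-2,4-dimethoxyphenyl]-2-[4-(benzyloxy)-2-(methoxymethoxy)phenyl]-2-[2,6-bis(benzyloxy)-4-(triisopropylsilyloxy)phenyl]ethyl boronic ester of diol 11, via α-chloro boronic ester 18 (not isolated)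
Conditions: CH2Cl2, n-BuLi, THF, −100 °C; 13; ZnCl2, −100 °C → rt; short NH4Cl work-up, crude 18 in THF; 17, −78 °C → rt
Reagents that add atoms: dichloromethyllithium [Li]C(Cl)Cl (made in the flask from dichloromethane ClCCl and n-butyllithium [Li]CCCC)
Why: Dichloromethyllithium adds to boron of 13 and, on warming under ZnCl2, the diarylmethyl group shifts from boron to carbon with retention at C4 and loss of one chloride, which forms C3–C4 and should give the (1S)-chloride 18. Grignard reagent 17 then adds to boron of 18 and its aryl group shifts anti to the remaining chloride, which forms C3–C1' with inversion and sets C3 as R. The closest known reaction type is the Matteson homologation of a chiral-diol boronic ester followed by Grignard substitution of the α-chloride, two successive 1,2-metallate shifts; no ring is closed. The new stereocentre C3 is under reagent control: the (R,R)-diol together with ZnCl2 decides which diastereotopic chloride leaves, and the second shift is stereospecific. The step needs this control to override any bias from the neighbouring C4 centre and needs substitution at boron to outrun dehydrochlorination and chloride-induced epimerisation. The C2-symmetric dicyclohexyl diol, the non-benzylic nature of the C–Cl carbon, ZnCl2 as chloride scavenger and borate formation at low temperature should secure it.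

Step 12
Reactants: 19 secondary boronic ester
Product: 20 (4R,5R)-2-{(2R,3S)-2-[3-(benzyloxy)-2,4-dimethoxyphenyl]-3-[4-(benzyloxy)-2-(methoxymethoxy)phenyl]-3-[2,6-bis(benzyloxy)-4-(triisopropylsilyloxy)phenyl]propyl}-4,5-dicyclohexyl-1,3,2-dioxaborolane
Conditions: BrCH2Cl, n-BuLi, THF, −78 °C → rt
Reagents that add atoms: chloromethyllithium [Li]CCl (made in the flask from bromochloromethane ClCBr and n-butyllithium [Li]CCCC)
Why: Matteson one-carbon homologation, in which the carbenoid formed in the presence of the ester adds to boron and the benzylic C3 group shifts to CH2 with retention, installs the C2 methylene without touching C3 or C4.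

Step 13
Reactants: 20 primary boronic ester
Product: 21 (2R,3S)-2-[3-(benzyloxy)-2,4-dimethoxyphenyl]-3-[4-(benzyloxy)-2-(methoxymethoxy)phenyl]-3-[2,6-bis(benzyloxy)-4-(triisopropylsilyloxy)phenyl]propan-1-ol
Conditions: H2O2 (30 %), NaOH (aq), THF, 0 °C
Reagents that add atoms: hydrogen peroxide OO
Why: Oxidation of the C–B bond by hydroperoxide (1,2-shift from boron to oxygen) gives the primary alcohol, releases the diol for recovery, and at 0 °C should spare the aryl silyl ether.

Step 14
Reactants: 21 MOM-protected alcohol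
Product: 22 5-(benzyloxy)-2-{(1S,2R)-2-[3-(benzyloxy)-2,4-dimethoxyphenyl]-1-[2,6-bis(benzyloxy)-4-(triisopropylsilyloxy)phenyl]-3-hydroxypropyl}phenol
Conditions: p-TsOH·H2O (cat.), MeOH/CH2Cl2, rt → 35 °C
Reagents that add atoms: none
Why: Acid-catalysed acetal exchange with methanol cleaves the aryl MOM ether under conditions mild enough for the benzyl ethers, the aryl silyl ether and the acid-sensitive C4–aryl bond.

Step 15
Reactants: 22 phenol alcohol
Product: 23 (3R,4S)-7-(benzyloxy)-3-[3-(benzyloxy)-2,4-dimethoxyphenyl]-4-[2,6-bis(benzyloxy)-4-(triisopropylsilyloxy)phenyl]chromane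
Conditions: PPh3, DIAD, THF, 0 °C → rt
Reagents that add atoms: none
Why: Intramolecular Mitsunobu etherification of the only free phenol onto the primary carbon closes ring C (O1–C2, 6-exo-tet) without touching either stereocentre and should give the 3,4-trans chroman.

Step 16
Reactants: 23 silyl-protected chroman
Product: 24 3,5-bis(benzyloxy)-4-{(3R,4S)-7-(benzyloxy)-3-[3-(benzyloxy)-2,4-dimethoxyphenyl]chroman-4-yl}phenol
Conditions: TBAF, THF, 0 °C
Reagents that add atoms: none
Why: Fluoride cleavage of the single silyl ether frees only the para-oxygen of the phloroglucinol ring, which fixes the regiochemistry of the flavanone.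

Step 17
Reactants: 25 4-hydroxybenzaldehyde
Product: 26 benzyl 4-formylphenyl carbonate
Conditions: CbzCl, Et3N, CH2Cl2, 0 °C
Reagents that add atoms: benzyl chloroformate O=C(Cl)OCc1ccccc1
Why: O-acylation of the phenol gives an electron-poor, hydrogenolysable protecting group that should suppress ionisation at the benzylic carbon in steps 20 to 22.

Step 18
Reactants: 26 benzyl 4-formylphenyl carbonate
Product: 27 tert-butyl 3-{4-[(benzyloxycarbonyl)oxy]phenyl}-3-oxopropanoate
Conditions: tert-butyl diazoacetate, NbCl5 (5 mol %), CH2Cl2, rt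
Reagents that add atoms: tert-butyl diazoacetate CC(C)(C)OC(=O)C=[N+]=[N-]
Why: Roskamp homologation (Lewis-acid-promoted addition of the diazo ester to the aldehyde, 1,2-hydride shift and loss of N2) converts the aromatic aldehyde into the β-keto ester in one operation.

Step 19
Reactants: 27 β-keto ester
Product: 28 tert-butyl (3R)-3-{4-[(benzyloxycarbonyl)oxy]phenyl}-3-hydroxypropanoate
Conditions: RuCl(p-cymene)[(R,R)-TsDPEN] (1 mol %), HCO2H/Et3N (5:2), DMF, rt → 40 °C
Reagents that add atoms: none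
Why: Noyori–Ikariya asymmetric transfer hydrogenation of the aryl ketone should deliver hydride to one carbonyl face under catalyst control and give the (R)-carbinol, while the carbonate and the tert-butyl ester are not reduced.

Step 20
Reactants: 24 para-phenol; 28 (R)-β-hydroxy ester
Product: 29 tert-butyl (3S)-3-{4-[(benzyloxycarbonyl)oxy]phenyl}-3-(3,5-bis(benzyloxy)-4-{(3R,4S)-7-(benzyloxy)-3-[3-(benzyloxy)-2,4-dimethoxyphenyl]chroman-4-yl}phenoxy)propanoate
Conditions: PPh3, DIAD, toluene, 0 °C → rt (28 in excess)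
Reagents that add atoms: none
Why: Mitsunobu etherification, an SN2 displacement of the oxyphosphonium group by the unhindered phenol, should invert the carbinol carbon and so set the future flavanone C2 as S, the electron-poor aryl group holding back the ionisation pathway.

Step 21
Reactants: 29 tert-butyl ester
Product: 31 (3S)-3-{4-[(benzyloxycarbonyl)oxy]phenyl}-3-(3,5-bis(benzyloxy)-4-{(3R,4S)-7-(benzyloxy)-3-[3-(benzyloxy)-2,4-dimethoxyphenyl]chroman-4-yl}phenoxy)propanoic acid, via trimethylsilyl ester 30 (not isolated)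
Conditions: TMSOTf, 2,6-lutidine, CH2Cl2, 0 °C; then H2O/MeOH work-up
Reagents that add atoms: none
Why: Silyl-triflate-mediated cleavage of the tert-butyl ester (loss of isobutene to the silyl ester, then hydrolysis) frees the acid without base, so neither the aryl carbonate nor the β-aryloxy group is lost by hydrolysis or elimination.

Step 22
Reactants: 31 β-aryloxy acid
Product: 32 (2S)-5,7-bis(benzyloxy)-6-{(3R,4S)-7-(benzyloxy)-3-[3-(benzyloxy)-2,4-dimethoxyphenyl]chroman-4-yl}-2-{4-[(benzyloxycarbonyl)oxy]phenyl}chroman-4-one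
Conditions: (CF3CO)2O, CH2Cl2, 0 °C
Reagents that add atoms: none
Why: Intramolecular Friedel–Crafts acylation through the mixed trifluoroacetic anhydride should close the pyranone ring at either of the two equivalent positions ortho to the ether oxygen of the highly activated ring, which leads to a single constitution and leaves C2 untouched.

Step 23
Reactants: 32 protected flavanone
Product: 33 (2S)-5,7-dihydroxy-6-[(3R,4S)-7-hydroxy-3-(3-hydroxy-2,4-dimethoxyphenyl)chroman-4-yl]-2-(4-hydroxyphenyl)chroman-4-one (CNP0267463.1)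
Conditions: H2 (1 atm), Pd/C (10 %), EtOAc/MeOH, rt, monitored closely
Reagents that add atoms: none
Why: Hydrogenolysis removes the four benzyl ethers and the benzyl carbonate (with loss of CO2) under neutral conditions, which should avoid the base-induced ring opening that would racemise the flavanone C2.

**Compound list**

1 | 4-(benzyloxy)-2-hydroxybenzaldehyde | O=Cc1ccc(OCc2ccccc2)cc1O | starting material
2 | 4-(benzyloxy)-2-(methoxymethoxy)benzaldehyde | COCOc1cc(OCc2ccccc2)ccc1C=O | intermediate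
3 | 3,5-bis(benzyloxy)phenol | Oc1cc(OCc2ccccc2)cc(OCc2ccccc2)c1 | starting material
4 | [3,5-bis(benzyloxy)phenoxy]triisopropylsilane | CC(C)[Si](Oc1cc(OCc2ccccc2)cc(OCc2ccccc2)c1)(C(C)C)C(C)C | intermediate
5 | [2,6-bis(benzyloxy)-4-(triisopropylsilyloxy)phenyl]lithium | [Li]c1c(OCc2ccccc2)cc(O[Si](C(C)C)(C(C)C)C(C)C)cc1OCc1ccccc1 | intermediate
6 | racemic lithium [4-(benzyloxy)-2-(methoxymethoxy)phenyl][2,6-bis(benzyloxy)-4-(triisopropylsilyloxy)phenyl]methanolate | COCOc1cc(OCc2ccccc2)ccc1C(O[Li])c1c(OCc2ccccc2)cc(O[Si](C(C)C)(C(C)C)C(C)C)cc1OCc1ccccc1 | intermediate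
7 | racemic [4-(benzyloxy)-2-(methoxymethoxy)phenyl][2,6-bis(benzyloxy)-4-(triisopropylsilyloxy)phenyl]methyl acetate | COCOc1cc(OCc2ccccc2)ccc1C(OC(C)=O)c1c(OCc2ccccc2)cc(O[Si](C(C)C)(C(C)C)C(C)C)cc1OCc1ccccc1 | intermediate
8 | 3,5-bis(benzyloxy)-4-{[4-(benzyloxy)-2-(methoxymethoxy)phenyl]methylidene}cyclohexa-2,5-dien-1-one | COCOc1cc(OCc2ccccc2)ccc1C=C1C(OCc2ccccc2)=CC(=O)C=C1OCc1ccccc1 | intermediate
9 | 3,5-bis(benzyloxy)-4-{(S)-[4-(benzyloxy)-2-(methoxymethoxy)phenyl](4,4,5,5-tetramethyl-1,3,2-dioxaborolan-2-yl)methyl}phenol | COCOc1cc(OCc2ccccc2)ccc1[C@H](B1OC(C)(C)C(C)(C)O1)c1c(OCc2ccccc2)cc(O)cc1OCc1ccccc1 | intermediate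
10 | potassium (S)-[4-(benzyloxy)-2-(methoxymethoxy)phenyl][2,6-bis(benzyloxy)-4-hydroxyphenyl]methyl trifluoroborate | COCOc1cc(OCc2ccccc2)ccc1[C@H]([B-](F)(F)F)c1c(OCc2ccccc2)cc(O)cc1OCc1ccccc1.[K+] | intermediate
11 | (1R,2R)-1,2-dicyclohexylethane-1,2-diol | O[C@H](C1CCCCC1)[C@H](O)C1CCCCC1 | starting material
12 | 3,5-bis(benzyloxy)-4-{(S)-[4-(benzyloxy)-2-(methoxymethoxy)phenyl][(4R,5R)-4,5-dicyclohexyl-1,3,2-dioxaborolan-2-yl]methyl}phenol | COCOc1cc(OCc2ccccc2)ccc1[C@H](B1O[C@H](C2CCCCC2)[C@@H](C2CCCCC2)O1)c1c(OCc2ccccc2)cc(O)cc1OCc1ccccc1 | intermediate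
13 | (4R,5R)-2-{(S)-[4-(benzyloxy)-2-(methoxymethoxy)phenyl][2,6-bis(benzyloxy)-4-(triisopropylsilyloxy)phenyl]methyl}-4,5-dicyclohexyl-1,3,2-dioxaborolane | COCOc1cc(OCc2ccccc2)ccc1[C@H](B1O[C@H](C2CCCCC2)[C@@H](C2CCCCC2)O1)c1c(OCc2ccccc2)cc(O[Si](C(C)C)(C(C)C)C(C)C)cc1OCc1ccccc1 | intermediate
14 | 2,6-dimethoxyphenol | COc1cccc(OC)c1O | starting material
15 | 2-(benzyloxy)-1,3-dimethoxybenzene | COc1cccc(OC)c1OCc1ccccc1 | intermediate
16 | 2-(benzyloxy)-4-bromo-1,3-dimethoxybenzene | COc1ccc(Br)c(OC)c1OCc1ccccc1 | intermediate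
17 | [3-(benzyloxy)-2,4-dimethoxyphenyl]magnesium bromide | COc1ccc([Mg]Br)c(OC)c1OCc1ccccc1 | intermediate
18 | (4R,5R)-2-{(1S,2S)-1-chloro-2-[4-(benzyloxy)-2-(methoxymethoxy)phenyl]-2-[2,6-bis(benzyloxy)-4-(triisopropylsilyloxy)phenyl]ethyl}-4,5-dicyclohexyl-1,3,2-dioxaborolane | Cl[C@@H](B1O[C@H](C2CCCCC2)[C@@H](C2CCCCC2)O1)[C@@H](c1ccc(OCc2ccccc2)cc1OCOC)c1c(OCc2ccccc2)cc(O[Si](C(C)C)(C(C)C)C(C)C)cc1OCc1ccccc1 | intermediate
19 | (4R,5R)-2-{(1R,2S)-1-[3-(benzyloxy)-2,4-dimethoxyphenyl]-2-[4-(benzyloxy)-2-(methoxymethoxy)phenyl]-2-[2,6-bis(benzyloxy)-4-(triisopropylsilyloxy)phenyl]ethyl}-4,5-dicyclohexyl-1,3,2-dioxaborolane | COc1ccc([C@H](B2O[C@H](C3CCCCC3)[C@@H](C3CCCCC3)O2)[C@@H](c2ccc(OCc3ccccc3)cc2OCOC)c2c(OCc3ccccc3)cc(O[Si](C(C)C)(C(C)C)C(C)C)cc2OCc2ccccc2)c(OC)c1OCc1ccccc1 | intermediate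
20 | (4R,5R)-2-{(2R,3S)-2-[3-(benzyloxy)-2,4-dimethoxyphenyl]-3-[4-(benzyloxy)-2-(methoxymethoxy)phenyl]-3-[2,6-bis(benzyloxy)-4-(triisopropylsilyloxy)phenyl]propyl}-4,5-dicyclohexyl-1,3,2-dioxaborolane | COc1ccc([C@H](CB2O[C@H](C3CCCCC3)[C@@H](C3CCCCC3)O2)[C@@H](c2ccc(OCc3ccccc3)cc2OCOC)c2c(OCc3ccccc3)cc(O[Si](C(C)C)(C(C)C)C(C)C)cc2OCc2ccccc2)c(OC)c1OCc1ccccc1 | intermediate
21 | (2R,3S)-2-[3-(benzyloxy)-2,4-dimethoxyphenyl]-3-[4-(benzyloxy)-2-(methoxymethoxy)phenyl]-3-[2,6-bis(benzyloxy)-4-(triisopropylsilyloxy)phenyl]propan-1-ol | COc1ccc([C@H](CO)[C@@H](c2ccc(OCc3ccccc3)cc2OCOC)c2c(OCc3ccccc3)cc(O[Si](C(C)C)(C(C)C)C(C)C)cc2OCc2ccccc2)c(OC)c1OCc1ccccc1 | intermediate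
22 | 5-(benzyloxy)-2-{(1S,2R)-2-[3-(benzyloxy)-2,4-dimethoxyphenyl]-1-[2,6-bis(benzyloxy)-4-(triisopropylsilyloxy)phenyl]-3-hydroxypropyl}phenol | COc1ccc([C@H](CO)[C@@H](c2ccc(OCc3ccccc3)cc2O)c2c(OCc3ccccc3)cc(O[Si](C(C)C)(C(C)C)C(C)C)cc2OCc2ccccc2)c(OC)c1OCc1ccccc1 | intermediate
23 | (3R,4S)-7-(benzyloxy)-3-[3-(benzyloxy)-2,4-dimethoxyphenyl]-4-[2,6-bis(benzyloxy)-4-(triisopropylsilyloxy)phenyl]chromane | COc1ccc([C@@H]2COc3cc(OCc4ccccc4)ccc3[C@H]2c2c(OCc3ccccc3)cc(O[Si](C(C)C)(C(C)C)C(C)C)cc2OCc2ccccc2)c(OC)c1OCc1ccccc1 | intermediate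
24 | 3,5-bis(benzyloxy)-4-{(3R,4S)-7-(benzyloxy)-3-[3-(benzyloxy)-2,4-dimethoxyphenyl]chroman-4-yl}phenol | COc1ccc([C@@H]2COc3cc(OCc4ccccc4)ccc3[C@H]2c2c(OCc3ccccc3)cc(O)cc2OCc2ccccc2)c(OC)c1OCc1ccccc1 | intermediate
25 | 4-hydroxybenzaldehyde | O=Cc1ccc(O)cc1 | starting material
26 | benzyl 4-formylphenyl carbonate | O=Cc1ccc(OC(=O)OCc2ccccc2)cc1 | intermediate
27 | tert-butyl 3-{4-[(benzyloxycarbonyl)oxy]phenyl}-3-oxopropanoate | CC(C)(C)OC(=O)CC(=O)c1ccc(OC(=O)OCc2ccccc2)cc1 | intermediate
28 | tert-butyl (3R)-3-{4-[(benzyloxycarbonyl)oxy]phenyl}-3-hydroxypropanoate | O[C@H](CC(=O)OC(C)(C)C)c1ccc(OC(=O)OCc2ccccc2)cc1 | intermediate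
29 | tert-butyl (3S)-3-{4-[(benzyloxycarbonyl)oxy]phenyl}-3-(3,5-bis(benzyloxy)-4-{(3R,4S)-7-(benzyloxy)-3-[3-(benzyloxy)-2,4-dimethoxyphenyl]chroman-4-yl}phenoxy)propanoate | COc1ccc([C@@H]2COc3cc(OCc4ccccc4)ccc3[C@H]2c2c(OCc3ccccc3)cc(O[C@@H](CC(=O)OC(C)(C)C)c3ccc(OC(=O)OCc4ccccc4)cc3)cc2OCc2ccccc2)c(OC)c1OCc1ccccc1 | intermediate
30 | trimethylsilyl ester corresponding to 29 | COc1ccc([C@@H]2COc3cc(OCc4ccccc4)ccc3[C@H]2c2c(OCc3ccccc3)cc(O[C@@H](CC(=O)O[Si](C)(C)C)c3ccc(OC(=O)OCc4ccccc4)cc3)cc2OCc2ccccc2)c(OC)c1OCc1ccccc1 | intermediate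
31 | (3S)-3-{4-[(benzyloxycarbonyl)oxy]phenyl}-3-(3,5-bis(benzyloxy)-4-{(3R,4S)-7-(benzyloxy)-3-[3-(benzyloxy)-2,4-dimethoxyphenyl]chroman-4-yl}phenoxy)propanoic acid | COc1ccc([C@@H]2COc3cc(OCc4ccccc4)ccc3[C@H]2c2c(OCc3ccccc3)cc(O[C@@H](CC(=O)O)c3ccc(OC(=O)OCc4ccccc4)cc3)cc2OCc2ccccc2)c(OC)c1OCc1ccccc1 | intermediate
32 | (2S)-5,7-bis(benzyloxy)-6-{(3R,4S)-7-(benzyloxy)-3-[3-(benzyloxy)-2,4-dimethoxyphenyl]chroman-4-yl}-2-{4-[(benzyloxycarbonyl)oxy]phenyl}chroman-4-one | COc1ccc([C@@H]2COc3cc(OCc4ccccc4)ccc3[C@H]2c2c(OCc3ccccc3)cc3c(c2OCc2ccccc2)C(=O)C[C@@H](c2ccc(OC(=O)OCc4ccccc4)cc2)O3)c(OC)c1OCc1ccccc1 | intermediate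
33 | (2S)-5,7-dihydroxy-6-[(3R,4S)-7-hydroxy-3-(3-hydroxy-2,4-dimethoxyphenyl)chroman-4-yl]-2-(4-hydroxyphenyl)chroman-4-one | COc1ccc([C@@H]2COc3cc(O)ccc3[C@H]2c2c(O)cc3c(c2O)C(=O)C[C@@H](c2ccc(O)cc2)O3)c(OC)c1O | target

**Step count and risks**

Total step count: 23.
Longest linear sequence: 16 steps (steps 2 to 7, 11 to 16, 20 to 23).

Steps most likely to fail:

1. Step 11. The ortho-substituted aryl Grignard reagent may form its borate only slowly at the crowded boron, so that dehydrochlorination across C3–C4 or migration of a diol oxygen competes. The bulky, stereogenic diarylmethyl group may also weaken the diol control of the first shift. Fallback: the C4–aryl bond is made instead by arylation of an isoflavan-4-yl cation. It sets out from bromide 16 and silyl ether 4 and comes back at chroman 23. Commercial 7-(benzyloxy)chroman-4-one F1 would be α-arylated with 16 (Pd2(dba)3, XPhos, NaOt-Bu, toluene) to the racemic isoflavanone F2. Transfer hydrogenation under dynamic kinetic resolution (RuCl(p-cymene)[TsDPEN] of the appropriate hand, HCO2H/Et3N) should give the cis-(3R,4R)-isoflavan-4-ol F3. Ionisation of F3 with BF3·OEt2 in CH2Cl2 at low temperature in the presence of 4 should let the arene attack through the carbon between its two benzyloxy groups, anti to the 3-aryl group, and give trans-chroman 23, so that steps 12 to 15 fall away.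

2. Step 5. The conjugate borylation may be slow or poorly face-selective, because the methide carbon is flanked by two benzyloxy groups and the quinone ring lacks the bulky groups of the usual substrates; the electron-rich benzylic boronate may also protodeboronate before it is converted to the trifluoroborate. Fallback: the chiral diol is used as resolving agent. It sets out from quinone methide 8 and comes back at boronic ester 12. Borylation with an achiral catalyst (CuCl, Xantphos, NaOt-Bu, B2pin2, MeOH, THF) would give the racemic pinacol boronate F4, and KHF2 the racemic trifluoroborate F5. Esterification with diol 11 as in step 6 gives 12 together with its C4 epimer F6; the two are diastereomers and would be separated by chromatography or crystallisation.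

3. Step 20. The activated β-hydroxy ester may eliminate to the cinnamate, and the oxyphosphonium intermediate may ionise at the benzylic carbon, which would erode the configuration instead of giving clean SN2 etherification. Fallback: the pyranone ring is built by the chalcone route. It sets out from phenol 24 and comes back at target 33. C-Acetylation of 24 ortho to the free hydroxyl (Ac2O, BF3·OEt2, through the aryl acetate and its Fries-type shift) would give the ortho-hydroxyacetophenone F7. Claisen–Schmidt condensation with commercial 4-(benzyloxy)benzaldehyde F8 (KOH, EtOH) gives the 2'-hydroxychalcone F9. Oxa-Michael cyclisation (NaOAc, EtOH, reflux), open only to the free para-oxygen, gives the flavanone as the (2S)-epimer F10 and the (2R)-epimer F11. These are diastereomers; F10 is separated, F11 is recycled through the chalcone with base, and hydrogenolysis of F10 (H2, Pd/C) gives 33.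

**Further compounds**

F1 | step 11 | 7-(benzyloxy)chroman-4-one | O=C1CCOc2cc(OCc3ccccc3)ccc12
F2 | step 11 | racemic 7-(benzyloxy)-3-[3-(benzyloxy)-2,4-dimethoxyphenyl]chroman-4-one | COc1ccc(C2COc3cc(OCc4ccccc4)ccc3C2=O)c(OC)c1OCc1ccccc1
F3 | step 11 | (3R,4R)-7-(benzyloxy)-3-[3-(benzyloxy)-2,4-dimethoxyphenyl]chroman-4-ol | COc1ccc([C@@H]2COc3cc(OCc4ccccc4)ccc3[C@@H]2O)c(OC)c1OCc1ccccc1
F4 | step 5 | racemic 3,5-bis(benzyloxy)-4-{[4-(benzyloxy)-2-(methoxymethoxy)phenyl](4,4,5,5-tetramethyl-1,3,2-dioxaborolan-2-yl)methyl}phenol | COCOc1cc(OCc2ccccc2)ccc1C(B1OC(C)(C)C(C)(C)O1)c1c(OCc2ccccc2)cc(O)cc1OCc1ccccc1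
F5 | step 5 | racemic potassium [4-(benzyloxy)-2-(methoxymethoxy)phenyl][2,6-bis(benzyloxy)-4-hydroxyphenyl]methyl trifluoroborate | COCOc1cc(OCc2ccccc2)ccc1C([B-](F)(F)F)c1c(OCc2ccccc2)cc(O)cc1OCc1ccccc1.[K+]
F6 | step 5 | 3,5-bis(benzyloxy)-4-{(R)-[4-(benzyloxy)-2-(methoxymethoxy)phenyl][(4R,5R)-4,5-dicyclohexyl-1,3,2-dioxaborolan-2-yl]methyl}phenol | COCOc1cc(OCc2ccccc2)ccc1[C@@H](B1O[C@H](C2CCCCC2)[C@@H](C2CCCCC2)O1)c1c(OCc2ccccc2)cc(O)cc1OCc1ccccc1
F7 | step 20 | 1-(2,4-bis(benzyloxy)-3-{(3R,4S)-7-(benzyloxy)-3-[3-(benzyloxy)-2,4-dimethoxyphenyl]chroman-4-yl}-6-hydroxyphenyl)ethan-1-one | COc1ccc([C@@H]2COc3cc(OCc4ccccc4)ccc3[C@H]2c2c(OCc3ccccc3)cc(O)c(C(C)=O)c2OCc2ccccc2)c(OC)c1OCc1ccccc1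
F8 | step 20 | 4-(benzyloxy)benzaldehyde | O=Cc1ccc(OCc2ccccc2)cc1
F9 | step 20 | (E)-1-(2,4-bis(benzyloxy)-3-{(3R,4S)-7-(benzyloxy)-3-[3-(benzyloxy)-2,4-dimethoxyphenyl]chroman-4-yl}-6-hydroxyphenyl)-3-[4-(benzyloxy)phenyl]prop-2-en-1-one | COc1ccc([C@@H]2COc3cc(OCc4ccccc4)ccc3[C@H]2c2c(OCc3ccccc3)cc(O)c(C(=O)/C=C/c3ccc(OCc4ccccc4)cc3)c2OCc2ccccc2)c(OC)c1OCc1ccccc1
F10 | step 20 | (2S)-5,7-bis(benzyloxy)-6-{(3R,4S)-7-(benzyloxy)-3-[3-(benzyloxy)-2,4-dimethoxyphenyl]chroman-4-yl}-2-[4-(benzyloxy)phenyl]chroman-4-one | COc1ccc([C@@H]2COc3cc(OCc4ccccc4)ccc3[C@H]2c2c(OCc3ccccc3)cc3c(c2OCc2ccccc2)C(=O)C[C@@H](c2ccc(OCc4ccccc4)cc2)O3)c(OC)c1OCc1ccccc1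
F11 | step 20 | (2R)-5,7-bis(benzyloxy)-6-{(3R,4S)-7-(benzyloxy)-3-[3-(benzyloxy)-2,4-dimethoxyphenyl]chroman-4-yl}-2-[4-(benzyloxy)phenyl]chroman-4-one | COc1ccc([C@@H]2COc3cc(OCc4ccccc4)ccc3[C@H]2c2c(OCc3ccccc3)cc3c(c2OCc2ccccc2)C(=O)C[C@H](c2ccc(OCc4ccccc4)cc2)O3)c(OC)c1OCc1ccccc1
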